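## Retrosynthetic overview

1. Feature (chain numbered as in geranylgeraniol, C1 = CH2Cl): the intact C20 chain carries two homochiral bromonium footprints. One is C6(Br, R)–C7(O) in the tetrahydropyran ring (O, C3, C4, C5, C6, C7), the other C14(Br, R)–C15(Me2) in the cyclohexane ring (C10–C15). C10–C11(OH) is the footprint of the alkene that attacked C15.
2. Key disconnection: O–C7, C6–Br, C10–C15, C14–Br and C11–OH are cut in one operation. This leads from bicyclic 6 (seven stereocentres) to the acyclic chlorodiol triene 4 (two stereocentres); one chiral Br+ catalyst sets C6, C7, C10, C11 and C14 as a group.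
3. 4 ⇒ epoxy chloride 3 (water opens C3 with inversion) ⇒ epoxy alcohol 2 (Appel) ⇒ geranylgeraniol 1 (Katsuki–Sharpless epoxidation sets C2 and C3).
4. Ring order: no ring before step 4; in that flask the tetrahydropyran closes first and the cyclohexane second.

Key step: step 4

Assumption: the catalyst of step 4 is taken as the antipode that delivers Br+ to the Re faces of C6 and C14; this antipode is assigned by a test on a geranyl model.

## Route

Step 1
Reactants: 1 (2E,6E,10E)-geranylgeraniol
Product: 2 (2R,3R)-2,3-epoxygeranylgeraniol
Conditions: Ti(OiPr)4 (10 mol %), D-(−)-DIPT (12 mol %), TBHP (1.5 equiv, decane), 4 Å MS, CH2Cl2, −20 °C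
Reagents that add atoms: tert-butyl hydroperoxide (TBHP), CC(C)(C)OO
Why: Katsuki–Sharpless asymmetric epoxidation: the titanium tartrate binds the allylic OH, so that only the C2=C3 alkene of the tetraene is oxidised, and the D-(−)-tartrate delivers oxygen to the face that gives the (2R,3R)-epoxide, which fixes C2 in its final spatial form and C3 in the form that step 3 inverts.

Step 2
Reactants: 2 (2R,3R)-2,3-epoxygeranylgeraniol
Product: 3 (2S,3R)-1-chloro-2,3-epoxide (epoxygeranylgeranyl chloride)
Conditions: PPh3 (1.3 equiv), CCl4, NaHCO3 (solid buffer), 70 °C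
Reagents that add atoms: carbon tetrachloride, ClC(Cl)(Cl)Cl
Why: Appel reaction: the oxyphosphonium salt of the primary C1–OH is displaced by chloride in an SN2 step under buffered, nearly neutral conditions that leave the epoxide and the three alkenes alone, and no stereocentre is touched (the C2 descriptor changes from R to S only because CH2Cl outranks C3).

Step 3
Reactants: 3 (2S,3R)-1-chloro-2,3-epoxide
Product: 4 (2S,3S,6E,10E)-1-chloro-3,7,11,15-tetramethylhexadeca-6,10,14-triene-2,3-diol
Conditions: HClO4 (5 mol %), THF/H2O 3:1, 0 °C
Reagents that add atoms: water, O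
Why: Acid-catalysed epoxide hydrolysis: water attacks the protonated epoxide from the back at the tertiary C3, the carbon that carries positive charge best because C2 is deactivated by the CH2Cl group, so that C3 is inverted to S and the C2–O bond (S) is kept, while the isolated trisubstituted alkenes are not hydrated by dilute acid at 0 °C.

Step 4
Reactants: 4 (2S,3S,6E,10E)-1-chloro-3,7,11,15-tetramethylhexadeca-6,10,14-triene-2,3-diol
Product: 6 target CNP0182369.1, via bromo-THP diene 5 (not isolated)
Conditions: the appropriate enantiomer of 3,3′-bis(2,4,6-triisopropylphenyl)-BINOL thiophosphoramide (20 mol %), DBDMH (0.52 equiv), HFIP (10 equiv), CH2Cl2/toluene 1:1, −78 °C; then H2O (5 equiv), DBDMH (0.55 equiv), −60 °C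
Reagents that add atoms: 1,3-dibromo-5,5-dimethylhydantoin (DBDMH), CC1(C)N(Br)C(=O)N(Br)C1=O; water, O
Why: Proposed new method: the sulfur of the chiral thiophosphoramide takes Br+ from DBDMH and, docked by hydrogen bonds on the C2/C3 diol, releases the first Br+ at the neighbouring C6=C7 alkene, whose bromiranium ion is opened at C7 by the C3 tertiary OH (6-endo closure of the tetrahydropyran, O–C7 bond, gives 5), after which the second Br+ goes to the sterically most open C14=C15 alkene, C10 of the remaining C10=C11 alkene attacks C15 through a chair (6-endo π-cyclisation, closes the cyclohexane, C10–C15 bond) and HFIP-bound water caps C11. The closest known reaction types are the thiophosphoramide/DBDMH-catalysed asymmetric bromocyclisation of polyenes, the N-bromoimide/HFIP 6-endo bromoetherification of γ,δ-unsaturated tertiary alcohols and the hydroxyl-terminated halonium- or Hg(II)-induced polyene cyclisation; new are their merger in one flask and the water termination under chiral Lewis-base control. C6 and C14 (both R) arise from Br+ delivery to the Re face of each CH= carbon, and since both alkenes show the catalyst the same local pattern RCH2–CH=C(CH3)R′, one catalyst antipode should serve both sites. C7 (S) follows from stereospecific anti addition to the E-alkene (Br and C8 trans-diequatorial), and here catalyst control is matched with the substrate chair that keeps the CH(OH)CH2Cl group on C3 equatorial and cis to C8. C10 (R) and C11 (R) follow from the chair and from anti addition across the E-configured C10=C11 alkene, which places Br, the C9 chain and the new OH all equatorial. The step needs the tetrahydropyran to close first, because a C11 cation formed while C6=C7 is still present would run on into that alkene, and this order is secured by nucleophile-assisted activation of C6=C7 through the catalyst-bound OH and by the two portions of DBDMH, while 6-endo over 5-exo and C3–OH over C2–OH rest on the tertiary cation character at C7 in the presence of HFIP and on the six- against seven-membered ring, and water capture over proton loss rests on excess water at low temperature.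

## Compound list

1 | (2E,6E,10E)-geranylgeraniol, (2E,6E,10E)-3,7,11,15-tetramethylhexadeca-2,6,10,14-tetraen-1-ol | OC/C=C(\C)CC/C=C(\C)CC/C=C(\C)CCC=C(C)C | starting material
2 | [(2R,3R)-3-methyl-3-[(3E,7E)-4,8,12-trimethyltrideca-3,7,11-trienyl]oxiran-2-yl]methanol | OC[C@H]1O[C@]1(C)CC/C=C(\C)CC/C=C(\C)CCC=C(C)C | intermediate
3 | (2S,3R)-2-(chloromethyl)-3-methyl-3-[(3E,7E)-4,8,12-trimethyltrideca-3,7,11-trienyl]oxirane | ClC[C@H]1O[C@]1(C)CC/C=C(\C)CC/C=C(\C)CCC=C(C)C | intermediate
4 | (2S,3S,6E,10E)-1-chloro-3,7,11,15-tetramethylhexadeca-6,10,14-triene-2,3-diol | O[C@](C)([C@H](O)CCl)CC/C=C(\C)CC/C=C(\C)CCC=C(C)C | intermediate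
5 | bromo-THP diene, (1S)-1-[(2S,5R,6S)-5-bromo-6-[(3E)-4,8-dimethylnona-3,7-dienyl]-2,6-dimethyloxan-2-yl]-2-chloroethanol | CC(C)=CCC/C(C)=C/CC[C@]1(C)O[C@](C)([C@H](O)CCl)CC[C@H]1Br | intermediate
6 | (1R,2R,4R)-4-bromo-2-{2-[(2S,3R,6S)-3-bromo-6-[(1S)-2-chloro-1-hydroxyethyl]-2,6-dimethyloxan-2-yl]ethyl}-1,3,3-trimethylcyclohexan-1-ol | CC1(C)[C@H](Br)CC[C@@](C)(O)[C@@H]1CC[C@]1(C)O[C@](C)([C@H](O)CCl)CC[C@H]1Br | target

Total step count: 4. Longest linear sequence: 4.

## Steps most likely to fail

**Step 4 (bears the label).**
- Br+ may reach the terminal alkene while C6=C7 is still intact, so that the cation cascade runs through C6=C7 to a tricyclic ether.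
- Uncatalysed Br+ transfer and olefin-to-olefin bromonium exchange may erode facial control at the remote C14=C15 alkene.
- 5-exo closure to a tetrahydrofuran may compete with the 6-endo closure.
- Proton loss from the C11 cation may compete with water capture.

The fallback uses known chemistry. It closes the rings one at a time and brings in the C11 oxygen by a radical hydration instead of by cation capture. It sets out from 4 and comes back at 6. Compound 4 is treated with NBS (1 equiv) in HFIP over 4 Å MS at 0 °C, and bromo-THP diene 5 is isolated. Compound 5 is then cyclised under the established anhydrous asymmetric protocol (chiral thiophosphoramide, DBDMH, toluene/CH2Cl2, −78 °C). This protocol ends by proton loss and should give the endocyclic C11=C12 alkene F1 together with the exocyclic C11 methylidene isomer F2. A Mukaiyama hydration of the unseparated pair (Mn(dpm)3 cat., PhSiH3, O2, i-PrOH, then P(OEt)3) is stereoconvergent, since both alkenes give the same C11 tertiary radical. O2 should trap this radical from the equatorial side, because the axial side is shielded by the axial C15 methyl group, to give 6.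

**Step 3.** Partial SN1 character at C3 may erode the inversion, and a 1,2-hydride shift in the opened cation may divert material to a ketone. The fallback replaces free acid hydrolysis by a chelate-directed opening of the epoxy alcohol and moves the chlorination to the end. It sets out from 2 and comes back at 4. Ti(OiPr)4 (1.5 equiv) and PhCO2H in CH2Cl2 bind the C1 alkoxide and the epoxide oxygen and deliver benzoate in an SN2 manner to C3, which should give the C3 benzoate F3. K2CO3 in MeOH cleaves the ester (wherever it may have migrated) to the (2R,3S)-triol F4. A primary-selective Appel chlorination (PPh3, CCl4, pyridine, 0 °C to rt) then leads to 4.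

**Step 2.** The acid-labile trisubstituted epoxide may be opened by chloride or by traces of HCl at the temperature of the Appel reaction. In the fallback chloride never meets the epoxide. It sets out from 2 and comes back at 4. TsCl, Et3N and DMAP in CH2Cl2 at 0 °C park the C1 oxygen as the epoxy tosylate F5. HClO4 (cat.) in THF/H2O hydrolyses the epoxide at C3 with inversion to the diol tosylate F6. LiCl in DMF at 40 °C displaces the primary sulfonate under neutral conditions to give 4.

## Further compounds

F1 | step 4 | endocyclic C11=C12 alkene, (1S)-1-[(2S,5R,6S)-5-bromo-6-{2-[(1S,5R)-5-bromo-2,6,6-trimethylcyclohex-2-enyl]ethyl}-2,6-dimethyloxan-2-yl]-2-chloroethanol | CC1(C)[C@H](Br)CC=C(C)[C@@H]1CC[C@]1(C)O[C@](C)([C@H](O)CCl)CC[C@H]1Br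
F2 | step 4 | exocyclic C11 methylidene isomer of F1 | CC1(C)[C@H](Br)CCC(=C)[C@@H]1CC[C@]1(C)O[C@](C)([C@H](O)CCl)CC[C@H]1Br
F3 | step 3 | (2R,3S,6E,10E)-1,2-dihydroxy-3,7,11,15-tetramethylhexadeca-6,10,14-trien-3-yl benzoate | O=C(O[C@](C)([C@H](O)CO)CC/C=C(\C)CC/C=C(\C)CCC=C(C)C)c1ccccc1
F4 | step 3 | (2R,3S,6E,10E)-3,7,11,15-tetramethylhexadeca-6,10,14-triene-1,2,3-triol | O[C@](C)([C@H](O)CO)CC/C=C(\C)CC/C=C(\C)CCC=C(C)C
F5 | step 2 | (2R,3R)-2,3-epoxygeranylgeranyl p-toluenesulfonate | Cc1ccc(cc1)S(=O)(=O)OC[C@H]1O[C@]1(C)CC/C=C(\C)CC/C=C(\C)CCC=C(C)C
F6 | step 2 | (2R,3S,6E,10E)-2,3-dihydroxy-3,7,11,15-tetramethylhexadeca-6,10,14-trien-1-yl p-toluenesulfonate | O[C@](C)([C@H](O)COS(=O)(=O)c1ccc(C)cc1)CC/C=C(\C)CC/C=C(\C)CCC=C(C)C
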